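**Retrosynthetic overview**
1. The dihydropyran is the only ring made, and it is formed last. Disconnect O1–C2: 6-endo opening of an (R)-epoxyprenyl side chain by the free ortho-OH next to the benzoyl group. The C3–O bond is never broken, so the epoxide CH becomes C3 (R).
2. The (R)-epoxide comes from face-selective mono-epoxidation of one of the two equivalent prenyl groups of unprotected clusiaphenone B. Oxidation and ring closure are telescoped, with no protecting groups.
3. Clusiaphenone B comes from 2,4,6-trihydroxybenzophenone and two prenyl bromide units (double aromatic C-prenylation).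
4. 2,4,6-Trihydroxybenzophenone comes from phloroglucinol and benzoyl chloride. Both carbocycles are bought.

Assumption: a crude intermediate carried on without purification counts as not isolated, so the telescoped oxidation/cyclisation is one step.

**Step 1**
Reactants: 1 phloroglucinol (benzene-1,3,5-triol); 2 benzoyl chloride
Product: 3 2,4,6-trihydroxybenzophenone
Conditions: AlCl3 (3.5 equiv), PhNO2, 65 °C; then ice/aq HCl
Reagents that add atoms: none
Why: Friedel–Crafts C-acylation of the most electron-rich arene available; any O-benzoate undergoes Fries rearrangement under the same conditions, and the first acyl group deactivates the ring against a second acylation.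

**Step 2**
Reactants: 3 2,4,6-trihydroxybenzophenone; 4 prenyl bromide (1-bromo-3-methylbut-2-ene, 2.1 equiv)
Product: 6 clusiaphenone B [2,4,6-trihydroxy-3,5-bis(3-methylbut-2-enyl)benzophenone], via monoprenyl phlorobenzophenone 5 (not isolated)
Conditions: KOH (2.1 equiv), H2O, N2, 0 °C → rt; then aq HCl
Reagents that add atoms: none
Why: C-selective alkylation of the ambident phloroglucinolate, a chemical copy of aromatic prenyl transfer; water hydrogen-bonds the oxygens so the soft allylic bromide reacts at the two free ring carbons, and the stoichiometry limits dearomatising third prenylation.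

**Step 3**
Reactants: 6 clusiaphenone B
Product: 8 (3R)-8-benzoyl-2,2-dimethyl-6-(3-methylbut-2-enyl)chroman-3,5,7-triol (target), via (R)-monoepoxide 7 (not isolated)
Conditions: (i) Shi ketone (D-fructose-derived, 0.5 equiv in two portions), Oxone (0.55 equiv = 1.1 equiv KHSO5), KHCO3 (pH 7–7.5), Bu4NHSO4 (5 mol %), MeCN–DMM/aq Na2EDTA, 0 °C, stop at ~60 % conversion; extract into CH2Cl2, dry; (ii) CSA (5 mol %), CH2Cl2, −20 → 0 °C
Reagents that add atoms: Oxone (active salt potassium peroxymonosulfate), [K+].[O-]S(=O)(=O)OO
Why: Proposed new method: the closest known chemistry is Shi asymmetric epoxidation of O-protected prenylarenes followed by acid-promoted "anti-Baldwin" 6-endo-tet phenol–epoxide closure to 3-chromanols, and here it is run on the free triphenol because the dioxirane attacks the trisubstituted C=C much faster than the benzoyl-deactivated, hydrogen-bonded ring that is largely un-ionised at pH ≤ 7.5; the spiro transition state of the D-fructose ketone delivers O to the face giving the (R)-oxirane (same sense as (R,R) from trans-alkenes), the two prenyl groups are equivalent so only conversion must be limited, and on protonation the oxirane opens at its cation-stabilising CMe2 end (bonds at the stereocentre untouched, R retained), with the most acidic 4-OH acting as internal hydrogen-bond donor to the oxirane oxygen and the free 2-OH attacking anti to it, which gives the 8-benzoyl chroman.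

**Compound list**
1 | phloroglucinol (benzene-1,3,5-triol) | Oc1cc(O)cc(O)c1 | starting material
2 | benzoyl chloride | O=C(Cl)c1ccccc1 | starting material
3 | 2,4,6-trihydroxybenzophenone | O=C(c1ccccc1)c1c(O)cc(O)cc1O | intermediate
4 | prenyl bromide (1-bromo-3-methylbut-2-ene) | CC(C)=CCBr | starting material
5 | 2,4,6-trihydroxy-3-(3-methylbut-2-enyl)benzophenone (not isolated) | CC(C)=CCc1c(O)cc(O)c(C(=O)c2ccccc2)c1O | intermediate
6 | clusiaphenone B, 2,4,6-trihydroxy-3,5-bis(3-methylbut-2-enyl)benzophenone | CC(C)=CCc1c(O)c(CC=C(C)C)c(O)c(C(=O)c2ccccc2)c1O | intermediate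
7 | {3-[((2R)-3,3-dimethyloxiran-2-yl)methyl]-2,4,6-trihydroxy-5-(3-methylbut-2-enyl)phenyl}(phenyl)methanone (not isolated) | CC(C)=CCc1c(O)c(C[C@H]2OC2(C)C)c(O)c(C(=O)c3ccccc3)c1O | intermediate
8 | (3R)-8-benzoyl-2,2-dimethyl-6-(3-methylbut-2-enyl)chroman-3,5,7-triol | CC(C)=CCc1c(O)c2c(c(C(=O)c3ccccc3)c1O)OC(C)(C)[C@H](O)C2 | target

**Total step count:** 3. **Longest linear sequence:** 3.

**Steps most likely to fail**

Step 3 carries the highest risk, with four failure modes:
- The oxidant may hydroxylate the fully substituted ring in a humulone-type dearomatisation.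
- Any phenolate formed can close 5-exo to the hydroxyisopropyl-dihydrobenzofuran.
- The 4-OH can close instead of the 2-OH, giving the 6-benzoyl-8-prenyl isomer.
- Mono-epoxidation is statistically capped near 50 %, though unreacted 6 is recovered.

The fallback sets out from 6 and returns at 8, and it enforces the closure with a blocking group. Ac2O (1.0 equiv)/Et3N in CH2Cl2 at −40 °C acylates the most acidic, non-chelated para-OH. This gives the still symmetric and less oxidisable 4-O-acetylclusiaphenone B F1. The same Shi epoxidation then gives the (R)-monoepoxide acetate F2. Catalytic CSA can only engage the one neighbouring free OH, giving the 5-O-acetyl chromanol F3. K2CO3/MeOH at 0 °C under N2 then releases 8.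

Step 2 is likely to give mono-, di-, gem-diprenylated (dearomatised) and O-prenylated products together, with a realistic yield of 30–50 %. The fallback sets out from 3 and returns at 6, replacing direct C-alkylation by sigmatropic C–C bond formation.
- Allyl bromide/K2CO3 in acetone gives 2,4-bis(allyloxy)-6-hydroxybenzophenone F4.
- Heating in N,N-diethylaniline (about 200 °C) effects a double aromatic Claisen rearrangement. An ortho shift, or a para shift via Cope, both converge on C3/C5, giving 3,5-diallyl-2,4,6-trihydroxybenzophenone F5.
- Cross-metathesis with 2-methyl-2-butene (Grubbs II, CH2Cl2, 40 °C) converts both allyl groups to prenyl groups and gives 6.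

Step 1 may suffer from O-benzoylation, double acylation and poorly soluble aluminium phenolates, all of which lower the yield. The fallback sets out from 1 and returns at 3, using a nitrile electrophile (Houben–Hoesch) that stops cleanly after one C–C bond. Benzonitrile, ZnCl2 and HCl gas in Et2O at 0 °C precipitate the ketiminium chloride F6. Boiling this salt in water hydrolyses it to 3.

**Further compounds**
F1 | step 3 | 4-benzoyl-3,5-dihydroxy-2,6-bis(3-methylbut-2-enyl)phenyl acetate (4-O-acetylclusiaphenone B) | CC(C)=CCc1c(O)c(C(=O)c2ccccc2)c(O)c(CC=C(C)C)c1OC(C)=O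
F2 | step 3 | 4-benzoyl-2-{[(2R)-3,3-dimethyloxiran-2-yl]methyl}-3,5-dihydroxy-6-(3-methylbut-2-enyl)phenyl acetate | CC(C)=CCc1c(O)c(C(=O)c2ccccc2)c(O)c(C[C@H]3OC3(C)C)c1OC(C)=O
F3 | step 3 | (3R)-8-benzoyl-3,7-dihydroxy-2,2-dimethyl-6-(3-methylbut-2-enyl)chroman-5-yl acetate | CC(C)=CCc1c(OC(C)=O)c2c(c(C(=O)c3ccccc3)c1O)OC(C)(C)[C@H](O)C2
F4 | step 2 | 2,4-bis(allyloxy)-6-hydroxybenzophenone | C=CCOc1cc(O)c(C(=O)c2ccccc2)c(OCC=C)c1
F5 | step 2 | 3,5-diallyl-2,4,6-trihydroxybenzophenone | C=CCc1c(O)c(CC=C)c(O)c(C(=O)c2ccccc2)c1O
F6 | step 1 | phenyl(2,4,6-trihydroxyphenyl)methaniminium chloride | [Cl-].[NH2+]=C(c1ccccc1)c1c(O)cc(O)cc1O
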